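**Retrosynthetic overview**
1. Ring labels: A is the end with two free phenols, B is the middle ring, C carries the methyl ester. Each ring is numbered C1 (bears the carbonyl), C2 (OH), C4 (para O), C6 (CH3).
2. Feature used: ring B has O at C2 and C4, H at C3 and C5, and its C1 carboxyl beside the C6 methyl. This maps atom for atom onto a 1,1,3-oxygenated buta-1,3-diene (C2–C3–C4–C5) joined to a but-2-ynoate (C1, C6, CH3, C=O).
3. First disconnections: the three O-benzyl groups and the chelated ring B O2-methyl group (one BCl3 step). Then the A–B ester bond, giving 2,4-di-O-benzylorsellinic acid and a B–C depside with free O4.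
4. Key disconnection: C1–C2 and C5–C6 of ring B. This gives 1,1-dimethoxy-3-(trimethylsilyloxy)buta-1,3-diene and the but-2-ynoate of O2-benzyl methyl orsellinate, which already holds the B–C ester bond.
5. Ring order: rings A and C are bought as methyl orsellinate. Ring B is the only ring made, grown on ring C before ring A is attached.

Key step: step 8

Remark on the chemistry: the target has no stereocentre. The O2-benzyl ether of ring C is installed before the but-2-ynoate, under a temporary O4-allyl ether. Basic benzylation of a phenol that already carries an aryl ynoate would invite phenoxide conjugate addition and acyl transfer.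

**Step 1**
Reactants: 1 1,1-dichloroethene; 2 acetyl chloride
Product: 4 4,4-dichlorobut-3-en-2-one, via 4,4,4-trichlorobutan-2-one 3 (not isolated)
Conditions: AlCl3 (1.1 equiv), CH2Cl2, 0 °C to rt; ice/aq HCl; then steam distillation
Reagents that add atoms: none
Why: Friedel–Crafts-type acylation of an alkene, in which the acylium ion from 2 and AlCl3 attacks the CH2 terminus of 1 so that the cation sits on the chlorine-bearing carbon, chloride capture gives 3, and loss of HCl from this β-trichloromethyl ketone is driven by conjugation with the carbonyl.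

**Step 2**
Reactants: 4 4,4-dichlorobut-3-en-2-one
Product: 5 4,4-dimethoxybut-3-en-2-one
Conditions: NaOMe (2.2 equiv), MeOH, 0 °C to rt
Reagents that add atoms: sodium methoxide, [Na+].[O-]C
Why: Two consecutive addition–elimination substitutions (nucleophilic vinylic substitution) at the β-carbon of this vinylogous acid chloride exchange both chlorides for methoxide and should stop at the push–pull keto ketene acetal, which is a poor acceptor.

**Step 3**
Reactants: 5 4,4-dimethoxybut-3-en-2-one
Product: 6 1,1-dimethoxy-3-(trimethylsilyloxy)buta-1,3-diene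
Conditions: Me3SiCl, Et3N, ZnCl2 (cat.), toluene, 40 °C; filtration, distillation
Reagents that add atoms: chlorotrimethylsilane, C[Si](C)(C)Cl
Why: Silyl enol ether formation by soft enolisation, in which the methyl group is the only enolisable position of 5, so ZnCl2-assisted deprotonation by Et3N and O-silylation can give only the 2-silyloxydiene 6, isolated without contact with water.

**Step 4**
Reactants: 7 methyl orsellinate (methyl 2,4-dihydroxy-6-methylbenzoate)
Product: 8 methyl 4-(allyloxy)-2-hydroxy-6-methylbenzoate
Conditions: allyl bromide (1.05 equiv), K2CO3 (1.1 equiv), acetone, reflux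
Reagents that add atoms: allyl bromide, C=CCBr
Why: Williamson ether synthesis made regioselective by the substrate, since the 2-hydroxyl is locked in a hydrogen bond to the neighbouring ester carbonyl while the 4-hydroxyl is the more acidic and freer one, so one equivalent of halide should go to O4.

**Step 5**
Reactants: 8 methyl 4-(allyloxy)-2-hydroxy-6-methylbenzoate
Product: 9 methyl 4-(allyloxy)-2-(benzyloxy)-6-methylbenzoate
Conditions: BnBr (1.5 equiv), K2CO3 (2 equiv), DMF, 60 °C
Reagents that add atoms: benzyl bromide, BrCc1ccccc1
Why: Williamson ether synthesis under more forcing conditions (dipolar aprotic solvent, heat, excess halide) alkylates the one remaining chelated phenol, and the allyl ether and the hindered methyl ester are inert at a temperature far below that of a Claisen rearrangement.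

**Step 6**
Reactants: 9 methyl 4-(allyloxy)-2-(benzyloxy)-6-methylbenzoate
Product: 10 methyl 2-(benzyloxy)-4-hydroxy-6-methylbenzoate
Conditions: Pd(PPh3)4 (5 mol%), morpholine (5 equiv), THF, rt
Reagents that add atoms: none
Why: Tsuji–Trost-type deallylation, in which zerovalent palladium ionises the allyl aryl ether to a π-allyl complex and the phenoxide and morpholine takes the allyl group irreversibly, while the benzyl ether and the methyl ester have no such ionisation path.

**Step 7**
Reactants: 10 methyl 2-(benzyloxy)-4-hydroxy-6-methylbenzoate; 11 but-2-ynoic acid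
Product: 12 methyl 2-(benzyloxy)-4-(but-2-ynoyloxy)-6-methylbenzoate
Conditions: DCC (1.1 equiv), DMAP (5 mol%), CH2Cl2, 0 °C to rt
Reagents that add atoms: none
Why: Steglich esterification, a standard way to aryl but-2-ynoates, meets only one free hydroxyl in 10, and low temperature with catalytic DMAP holds back isomerisation of the ynoate to the allenoate.

**Step 8**
Reactants: 12 methyl 2-(benzyloxy)-4-(but-2-ynoyloxy)-6-methylbenzoate; 6 1,1-dimethoxy-3-(trimethylsilyloxy)buta-1,3-diene
Product: 15 methyl 2-(benzyloxy)-4-[(4-hydroxy-2-methoxy-6-methylbenzoyl)oxy]-6-methylbenzoate, via cyclohexa-1,4-diene adduct 13 (not isolated), via aryl trimethylsilyl ether 14 (not isolated)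
Conditions: 6 (3 equiv), toluene (concentrated), sealed tube, 120 °C; then 1 M HCl, THF, rt
Reagents that add atoms: none
Why: Normal-electron-demand Diels–Alder reaction followed by aromatisation, in which the unsubstituted CH2 terminus of 6, fed by the silyloxy and both methoxy groups, bonds to the methyl-bearing β-carbon of ynoate 12 (C5–C6) ahead of the bond between the ketene acetal carbon and the α-carbon (C1–C2), so bond formation is one-step but far from synchronous. Ring B is closed by this intermolecular [4+2] cycloaddition as cyclohexa-1,4-diene 13, which carries a ketal at C2 and a CH2 at C5, loses methanol by 1,4-elimination to arene 14 and gives up its silyl group to dilute acid. The closest known reaction type is the cycloaddition of 1,1-dialkoxy-3-silyloxybuta-1,3-dienes with alkyl 3-alkylpropiolates, which delivers 4-hydroxy-2-alkoxy-6-alkylbenzoates. Regioselectivity is the selectivity needed, and it is secured by pairing the most nucleophilic diene carbon with the electrophilic β-carbon of the ynoate, a match the reverse orientation lacks. Chemoselectivity rests on the alkyne being the only electron-poor π-bond of 12, on the aryloxy group making it a better acceptor than an alkyl ynoate, and on the excess of 6, which takes up the released methanol before it can attack the aryl ester. No stereocentre is formed, and the two oxygens of ring B come out differentiated, O4 as the phenol to be acylated in step 11 and O2 as a methyl ether.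

**Step 9**
Reactants: 7 methyl orsellinate
Product: 16 methyl 2,4-bis(benzyloxy)-6-methylbenzoate
Conditions: BnBr (2.5 equiv), K2CO3 (3 equiv), DMF, 60 °C
Reagents that add atoms: benzyl bromide, BrCc1ccccc1
Why: Double Williamson ether synthesis with excess benzyl bromide in DMF alkylates both the free and the chelated phenol of 7.

**Step 10**
Reactants: 16 methyl 2,4-bis(benzyloxy)-6-methylbenzoate
Product: 17 2,4-bis(benzyloxy)-6-methylbenzoic acid
Conditions: KOH, aq DMSO, 100 °C; then 2 M HCl, 0 °C
Reagents that add atoms: potassium hydroxide, [K+].[OH-]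
Why: Saponification of a doubly ortho-substituted benzoate needs the poorly solvated hydroxide of hot aqueous DMSO, under which benzyl aryl ethers are stable, and cold acidification avoids decarboxylation of the electron-rich acid.

**Step 11**
Reactants: 17 2,4-bis(benzyloxy)-6-methylbenzoic acid; 15 B–C depside with free ring B 4-hydroxyl
Product: 19 methyl 2-(benzyloxy)-4-{[4-{[2,4-bis(benzyloxy)-6-methylbenzoyl]oxy}-2-methoxy-6-methylbenzoyl]oxy}-6-methylbenzoate, via acyl trifluoroacetate 18 (not isolated)
Conditions: (CF3CO)2O (2.5 equiv), toluene, 0 °C to rt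
Reagents that add atoms: trifluoroacetic anhydride, O=C(OC(=O)C(F)(F)F)C(F)(F)F (its atoms are held only in 18, none in 19)
Why: Mixed-anhydride esterification, the classical depside coupling, in which the anhydride turns 17 into 18, whose acyl group gains acylium character from the ortho and para benzyloxy donors and so escapes the steric block of its two ortho substituents, and the ring B 4-hydroxyl is the only free hydroxyl of 15.

**Step 12**
Reactants: 19 protected tridepside
Product: 20 methyl gyrophorate (CNP0212402.0)
Conditions: BCl3 (1 M in CH2Cl2, 10 equiv), pentamethylbenzene (10 equiv), CH2Cl2, −78 °C, then 0 °C; ice/1 M HCl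
Reagents that add atoms: none
Why: Lewis-acid ether cleavage, in which BCl3 ionises the three aryl benzyl ethers at low temperature with pentamethylbenzene as a non-basic benzyl cation trap (Friedel–Crafts benzylation), and on warming boron held between the ring B ester carbonyl and the ortho methoxy oxygen lets chloride remove the methyl group by SN2, while the aryl ester links and the methyl ester should persist at 0 °C.

**Compound list**
1 | 1,1-dichloroethene | C=C(Cl)Cl | starting material
2 | acetyl chloride | CC(=O)Cl | starting material
3 | 4,4,4-trichlorobutan-2-one | CC(=O)CC(Cl)(Cl)Cl | intermediate (not isolated)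
4 | 4,4-dichlorobut-3-en-2-one | CC(=O)C=C(Cl)Cl | intermediate
5 | 4,4-dimethoxybut-3-en-2-one | CC(=O)C=C(OC)OC | intermediate
6 | 1,1-dimethoxy-3-(trimethylsilyloxy)buta-1,3-diene | COC(OC)=CC(=C)O[Si](C)(C)C | intermediate
7 | methyl orsellinate | COC(=O)c1c(C)cc(O)cc1O | starting material
8 | methyl 4-(allyloxy)-2-hydroxy-6-methylbenzoate | COC(=O)c1c(C)cc(OCC=C)cc1O | intermediate
9 | methyl 4-(allyloxy)-2-(benzyloxy)-6-methylbenzoate | COC(=O)c1c(C)cc(OCC=C)cc1OCc1ccccc1 | intermediate
10 | methyl 2-(benzyloxy)-4-hydroxy-6-methylbenzoate | COC(=O)c1c(C)cc(O)cc1OCc1ccccc1 | intermediate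
11 | but-2-ynoic acid | CC#CC(=O)O | starting material
12 | methyl 2-(benzyloxy)-4-(but-2-ynoyloxy)-6-methylbenzoate | COC(=O)c1c(C)cc(OC(=O)C#CC)cc1OCc1ccccc1 | intermediate
13 | cyclohexa-1,4-diene adduct (ring B: C1=C6, C3=C4, dimethyl ketal at C2, OSiMe3 at C4, CH2 at C5) | COC(=O)c1c(C)cc(OC(=O)C2=C(C)CC(O[Si](C)(C)C)=CC2(OC)OC)cc1OCc1ccccc1 | intermediate (not isolated)
14 | B–C depside, ring B 4-O-trimethylsilyl, 2-O-methyl | COC(=O)c1c(C)cc(OC(=O)c2c(C)cc(O[Si](C)(C)C)cc2OC)cc1OCc1ccccc1 | intermediate (not isolated)
15 | methyl 2-(benzyloxy)-4-[(4-hydroxy-2-methoxy-6-methylbenzoyl)oxy]-6-methylbenzoate | COC(=O)c1c(C)cc(OC(=O)c2c(C)cc(O)cc2OC)cc1OCc1ccccc1 | intermediate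
16 | methyl 2,4-bis(benzyloxy)-6-methylbenzoate | COC(=O)c1c(C)cc(OCc2ccccc2)cc1OCc1ccccc1 | intermediate
17 | 2,4-bis(benzyloxy)-6-methylbenzoic acid | Cc1cc(OCc2ccccc2)cc(OCc2ccccc2)c1C(=O)O | intermediate
18 | 2,4-bis(benzyloxy)-6-methylbenzoic trifluoroacetic anhydride | Cc1cc(OCc2ccccc2)cc(OCc2ccccc2)c1C(=O)OC(=O)C(F)(F)F | intermediate (not isolated)
19 | protected tridepside (ring A 2,4-di-O-benzyl, ring B 2-O-methyl, ring C 2-O-benzyl) | COC(=O)c1c(C)cc(OC(=O)c2c(C)cc(OC(=O)c3c(C)cc(OCc4ccccc4)cc3OCc3ccccc3)cc2OC)cc1OCc1ccccc1 | intermediate
20 | methyl gyrophorate, methyl 4-{[4-[(2,4-dihydroxy-6-methylbenzoyl)oxy]-2-hydroxy-6-methylbenzoyl]oxy}-2-hydroxy-6-methylbenzoate | COC(=O)c1c(C)cc(OC(=O)c2c(C)cc(OC(=O)c3c(C)cc(O)cc3O)cc2O)cc1O | target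

**Total step count:** 12
**Longest linear sequence:** 7 steps (7 → 8 → 9 → 10 → 12 → 15 → 19 → 20; steps 4, 5, 6, 7, 8, 11, 12)

**Steps most likely to fail**

1. Step 8.
   - The cycloaddition of the β-methyl-substituted ynoate may be slower than thermal decay or protonation of the diene.
   - The released methanol may cleave the aryl ester.
   - The fallback sets out from 8 and comes back at 15. Ring B is then taken from methyl orsellinate and joined by a classical depside coupling instead of being built.
   - Compound 8 is O-methylated at the chelated hydroxyl (MeI, K2CO3, DMF) to methyl 4-(allyloxy)-2-methoxy-6-methylbenzoate F1.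
   - F1 is saponified (KOH, aq DMSO, 100 °C) to 4-(allyloxy)-2-methoxy-6-methylbenzoic acid F2.
   - F2 is joined to phenol 10 by Steglich esterification (DCC, DMAP, CH2Cl2) to the O4-allyl B–C depside F3.
   - F3 is deallylated with Pd(PPh3)4 and morpholine to 15.

2. Step 12.
   - The chelated methyl ether may be cleaved incompletely at the temperature that the two depside bonds and the hindered methyl ester tolerate.
   - Ester scission may set in on further warming.
   - The fallback sets out from 15 and comes back at 20. The Lewis-acid step is moved to the smaller didepside, and the last step becomes a neutral hydrogenolysis.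
   - Compound 15 is treated with BCl3 and pentamethylbenzene (CH2Cl2, −78 to 0 °C) to give methyl lecanorate F4.
   - The only non-chelated hydroxyl of F4 (ring B O4) is acylated by 17 through 18 ((CF3CO)2O, toluene), giving the ring A di-O-benzyl tridepside F5.
   - H2 over Pd/C in EtOAc then removes the two benzyl groups to give 20.

3. Step 11.
   - A doubly ortho-substituted acid may acylate the electron-poor phenol only sluggishly.
   - Trifluoroacetylation of the phenol and acyl exchange at the existing depside bond may compete.
   - The fallback sets out from 15 and comes back at 20. Ring A is grown in the same way as ring B instead of being attached.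
   - Compound 15 is esterified with 11 (DCC, DMAP, CH2Cl2, 0 °C) to the ring B but-2-ynoate F6.
   - F6 is heated with diene 6 (toluene, 120 °C). It passes through the cyclohexa-1,4-diene adduct F7 and the ring A aryl trimethylsilyl ether F8.
   - After dilute HCl this gives the tridepside with ring A 4-hydroxyl free and 2-O-methyl F9.
   - BCl3 with pentamethylbenzene (−78 to 0 °C) then removes the one benzyl and the two chelated methyl groups to give 20.

**Further compounds**
F1 | step 8 | methyl 4-(allyloxy)-2-methoxy-6-methylbenzoate | COC(=O)c1c(C)cc(OCC=C)cc1OC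
F2 | step 8 | 4-(allyloxy)-2-methoxy-6-methylbenzoic acid | Cc1cc(OCC=C)cc(OC)c1C(=O)O
F3 | step 8 | methyl 4-{[4-(allyloxy)-2-methoxy-6-methylbenzoyl]oxy}-2-(benzyloxy)-6-methylbenzoate | COC(=O)c1c(C)cc(OC(=O)c2c(C)cc(OCC=C)cc2OC)cc1OCc1ccccc1
F4 | step 12 | methyl lecanorate, methyl 4-[(2,4-dihydroxy-6-methylbenzoyl)oxy]-2-hydroxy-6-methylbenzoate | COC(=O)c1c(C)cc(OC(=O)c2c(C)cc(O)cc2O)cc1O
F5 | step 12 | methyl gyrophorate ring A 2,4-dibenzyl ether | COC(=O)c1c(C)cc(OC(=O)c2c(C)cc(OC(=O)c3c(C)cc(OCc4ccccc4)cc3OCc3ccccc3)cc2O)cc1O
F6 | step 11 | but-2-ynoate of 15 at ring B O4 | COC(=O)c1c(C)cc(OC(=O)c2c(C)cc(OC(=O)C#CC)cc2OC)cc1OCc1ccccc1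
F7 | step 11 | cyclohexa-1,4-diene adduct of F6 and 6 | COC(=O)c1c(C)cc(OC(=O)c2c(C)cc(OC(=O)C3=C(C)CC(O[Si](C)(C)C)=CC3(OC)OC)cc2OC)cc1OCc1ccccc1
F8 | step 11 | tridepside, ring A 4-O-trimethylsilyl and 2-O-methyl | COC(=O)c1c(C)cc(OC(=O)c2c(C)cc(OC(=O)c3c(C)cc(O[Si](C)(C)C)cc3OC)cc2OC)cc1OCc1ccccc1
F9 | step 11 | tridepside, ring A 4-hydroxy-2-methoxy, ring B 2-methoxy, ring C 2-benzyloxy | COC(=O)c1c(C)cc(OC(=O)c2c(C)cc(OC(=O)c3c(C)cc(O)cc3OC)cc2OC)cc1OCc1ccccc1
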